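Assumption: the name "Luteone hydride" is read as the compound of the given SMILES, the hydrate of luteone, 6-(3-hydroxy-3-methylbutyl)-2′,4′,5,7-tetrahydroxyisoflavone; it has no stereocenter.

**Retrosynthetic overview**
- The target is reached by hydrogenolysis of its 2′,4′-di-O-benzyl ether.
- Ring A (C4a, C5, C6, C7, C8, C8a) carries oxygen on C5, C7 and C8a, the pattern of a cyclised triketide. C7, C6, C1″, C2″ and C3″ with its hydroxyl are the carbonyl carbon, the three ring methylenes, the quaternary carbon and the ring oxygen of 6,6-dimethyl-δ-valerolactone.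
- Ring A is therefore cut at C7–C8 and C5–C6. This gives a 5-aryl-2-methyl-4-pyranone-3-carboxylate (rings C and B; the 2-methyl is C8, the ester carbon is C5) and the lactone.
- The pyranone ring comes from methyl acetoacetate, C-acylated by the ring B arylacetyl chloride, and one formyl carbon.
- Order of ring formation: ring B is bought, ring C is made first, ring A last.

Key step: step 6

**Route**

Step 1
Reactants: 1 2,4-dihydroxyphenylacetic acid
Product: 3 2,4-bis(benzyloxy)phenylacetic acid, via benzyl 2,4-bis(benzyloxy)phenylacetate 2 (not isolated)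
Conditions: BnBr (3.3 equiv), K2CO3, DMF, 60 °C; then aq. NaOH, MeOH–THF, 60 °C; HCl to pH 2
Reagents that add atoms: benzyl bromide, BrCc1ccccc1; sodium hydroxide, [Na+].[OH-]
Why: Williamson alkylation benzylates both phenols and the carboxylate, and saponification of the single ester then returns the acid with the two aryl benzyl ethers untouched.

Step 2
Reactants: 3 2,4-bis(benzyloxy)phenylacetic acid
Product: 4 2,4-bis(benzyloxy)phenylacetyl chloride
Conditions: (COCl)2, cat. DMF, CH2Cl2, 0 °C → rt; concentrated and used crude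
Reagents that add atoms: oxalyl chloride, O=C(Cl)C(Cl)=O
Why: Acid chloride formation through the Vilsmeier-type chloroiminium catalyst runs under conditions that do not touch aryl benzyl ethers.

Step 3
Reactants: 4 2,4-bis(benzyloxy)phenylacetyl chloride; 5 methyl acetoacetate
Product: 6 methyl 2-acetyl-4-[2,4-bis(benzyloxy)phenyl]-3-oxobutanoate (enolised triacylmethane)
Conditions: MgCl2 (1 equiv), pyridine (2 equiv), CH2Cl2, 0 °C → rt; cold 1 M HCl work-up
Reagents that add atoms: none
Why: Soft enolisation of the β-keto ester as its magnesium chelate (Rathke-type C-acylation) directs the acid chloride to the central carbon, and the product stays protected as its chelate until the acidic work-up.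

Step 4
Reactants: 6 methyl 2-acetyl-4-[2,4-bis(benzyloxy)phenyl]-3-oxobutanoate
Product: 8 methyl 5-[2,4-bis(benzyloxy)phenyl]-2-methyl-4-oxo-4H-pyran-3-carboxylate, via enaminone 7 (not isolated)
Conditions: Me2NCH(OMe)2 (1.3 equiv), PhMe, 80 °C; then AcOH, 80 °C
Reagents that add atoms: N,N-dimethylformamide dimethyl acetal, COC(OC)N(C)C
Why: The amide acetal should condense at the aryl-activated methylene, as it does with benzyl ketones, and the acetyl enol oxygen then closes onto the enaminone carbon with loss of dimethylamine (6-endo addition–elimination), the pyranone counterpart of the deoxybenzoin-to-isoflavone closure and of the known pyranone synthesis from 2-acyl-1,3-diketones.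

Step 5
Reactants: 9 methyl 5-oxohexanoate
Product: 11 6,6-dimethyltetrahydro-2H-pyran-2-one, via methyl 5-hydroxy-5-methylhexanoate 10 (not isolated)
Conditions: MeMgBr (1.05 equiv), THF, −78 → 0 °C; 1 M HCl; then cat. TsOH·H2O, CH2Cl2, rt
Reagents that add atoms: methylmagnesium bromide, C[Mg]Br
Why: Grignard addition at low temperature is selective for the ketone over the ester, and the δ-hydroxy ester lactonises by intramolecular transesterification to the six-membered lactone.

Step 6
Reactants: 8 methyl 5-[2,4-bis(benzyloxy)phenyl]-2-methyl-4-oxo-4H-pyran-3-carboxylate; 11 6,6-dimethyltetrahydro-2H-pyran-2-one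
Product: 14 3-[2,4-bis(benzyloxy)phenyl]-5,7-dihydroxy-6-(3-hydroxy-3-methylbutyl)-4H-chromen-4-one, via lithium dienolate 12 (not isolated), via open-chain hydroxy keto ester 13 (not isolated)
Conditions: LiN(iPr)2 (1.1 equiv), THF, −78 °C; 11 (1.5 equiv), −78 → −30 °C; LiN(iPr)2 (2.6 equiv), −78 °C → rt; AcOH, then aq. NaH2PO4
Reagents that add atoms: none
Why: Proposed new method: LiN(iPr)2 removes a proton from the 2-methyl group of 8 (vinylogous to both the C4 ketone and the ester) to give dienolate 12, whose exocyclic carbon (future C8) adds to the lactone carbonyl of 11; opening of the adduct frees the tertiary alkoxide and leaves keto ester 13 as its C8 enolate, and the second charge of amide base removes a proton from the remote α-methylene (future C6) to give a dianion of the 1,3-dicarbonyl type. This terminal carbanion attacks the neighbouring methyl ester in a 6-exo-trig Dieckmann (Claisen) closure, methoxide leaves, and the cyclic 1,3-dione tautomerises to the aromatic 5,7-dihydroxy ring A with the side chain between the two oxygens. The closest known reactions are lateral lithiation–acylation of 2-methyl-4-pyranones and of ortho-toluates, and the base-mediated Claisen cyclisation of 3,5-dioxo esters to phloroglucinols and of 5-oxo esters to cyclohexane-1,3-diones; their union in one flask with a lactone as acyl donor is the untested part. No stereocenter is formed. The step needs acylation of 12 instead of enolisation of the lactone, which is served by forming 12 completely before 11 is added and by holding back the rest of the base until the acylation is over; it also needs carbon closure through C6, which is served by the dianion (its terminal carbon is the most nucleophilic site), by the fact that C8 cannot reach the ester and that attack of C6 on the C4 carbonyl would give a bridged anti-Bredt ring, and by the irreversible aromatisation that drains any reversibly formed enol lactone.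

Step 7
Reactants: 14 3-[2,4-bis(benzyloxy)phenyl]-5,7-dihydroxy-6-(3-hydroxy-3-methylbutyl)-4H-chromen-4-one
Product: 15 luteone hydrate, 3-(2,4-dihydroxyphenyl)-5,7-dihydroxy-6-(3-hydroxy-3-methylbutyl)-4H-chromen-4-one
Conditions: H2 (1 atm), 10% Pd/C, EtOAc–MeOH, rt; stopped after uptake of 2 equiv H2
Reagents that add atoms: none
Why: Catalytic hydrogenolysis cleaves aryl benzyl ethers faster than it saturates the chromone C2=C3 bond, and the neutral medium keeps the tertiary alcohol from dehydrating or cyclising onto the 5- or 7-hydroxyl.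

**Compound list**
1 | 2,4-dihydroxyphenylacetic acid | OC(=O)Cc1ccc(O)cc1O | starting material
2 | benzyl 2,4-bis(benzyloxy)phenylacetate | O=C(Cc1ccc(OCc2ccccc2)cc1OCc1ccccc1)OCc1ccccc1 | intermediate
3 | 2,4-bis(benzyloxy)phenylacetic acid | OC(=O)Cc1ccc(OCc2ccccc2)cc1OCc1ccccc1 | intermediate
4 | 2,4-bis(benzyloxy)phenylacetyl chloride | ClC(=O)Cc1ccc(OCc2ccccc2)cc1OCc1ccccc1 | intermediate
5 | methyl acetoacetate | CC(=O)CC(=O)OC | starting material
6 | methyl 2-acetyl-4-[2,4-bis(benzyloxy)phenyl]-3-oxobutanoate (drawn as the triketo form) | COC(=O)C(C(C)=O)C(=O)Cc1ccc(OCc2ccccc2)cc1OCc1ccccc1 | intermediate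
7 | methyl 2-acetyl-4-[2,4-bis(benzyloxy)phenyl]-5-(dimethylamino)-3-oxopent-4-enoate (enaminone, double-bond geometry without consequence) | COC(=O)C(C(C)=O)C(=O)C(=CN(C)C)c1ccc(OCc2ccccc2)cc1OCc1ccccc1 | intermediate
8 | methyl 5-[2,4-bis(benzyloxy)phenyl]-2-methyl-4-oxo-4H-pyran-3-carboxylate | COC(=O)c1c(C)occ(-c2ccc(OCc3ccccc3)cc2OCc2ccccc2)c1=O | intermediate
9 | methyl 5-oxohexanoate | CC(=O)CCCC(=O)OC | starting material
10 | methyl 5-hydroxy-5-methylhexanoate (formed as its bromomagnesium alkoxide) | CC(C)(O)CCCC(=O)OC | intermediate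
11 | 6,6-dimethyltetrahydro-2H-pyran-2-one | CC1(C)CCCC(=O)O1 | intermediate
12 | lithium dienolate of 8 (2-methylene ketene-acetal form) | C=C1OC=C(c2ccc(OCc3ccccc3)cc2OCc2ccccc2)C(=O)C1=C(OC)O[Li] | intermediate
13 | methyl 5-[2,4-bis(benzyloxy)phenyl]-2-(6-hydroxy-6-methyl-2-oxoheptyl)-4-oxo-4H-pyran-3-carboxylate (present as its lithium polyanion) | COC(=O)c1c(CC(=O)CCCC(C)(C)O)occ(-c2ccc(OCc3ccccc3)cc2OCc2ccccc2)c1=O | intermediate
14 | 3-[2,4-bis(benzyloxy)phenyl]-5,7-dihydroxy-6-(3-hydroxy-3-methylbutyl)-4H-chromen-4-one | CC(C)(O)CCc1c(O)cc2occ(-c3ccc(OCc4ccccc4)cc3OCc3ccccc3)c(=O)c2c1O | intermediate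
15 | luteone hydrate, 3-(2,4-dihydroxyphenyl)-5,7-dihydroxy-6-(3-hydroxy-3-methylbutyl)-4H-chromen-4-one | CC(C)(O)CCc1c(O)cc2occ(-c3ccc(O)cc3O)c(=O)c2c1O | target

**Step count**
Total steps: 7. Longest linear sequence: 6 (steps 1, 2, 3, 4, 6, 7); the lactone branch is step 5.

**Steps most likely to fail**

Step 6 (key step)
- What may go wrong:
  - Enolisation of the lactone by the amide base, or proton exchange between the dienolate and the first-formed ketone, may stall the acylation.
  - The ketone enolate may close through oxygen onto the ester to give a fused enol lactone instead of ring A.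
  - The amide or an enolate may add to the unsubstituted pyranone carbon and open ring C.
- Fallback: the two carbon–carbon bonds are made in separate operations by known reactions, setting out from 8 and 11 and coming back to the route at 14.
  - Lactone 11 is opened with MeNH(OMe)·HCl and AlMe3 in CH2Cl2 to the hydroxy Weinreb amide 5-hydroxy-N-methoxy-N,5-dimethylhexanamide F1.
  - Silylation with Et3SiOTf and 2,6-lutidine gives N-methoxy-N,5-dimethyl-5-(triethylsilyloxy)hexanamide F2.
  - The dienolate of 8 (LiN(iPr)2, 1.1 equiv, THF, −78 °C) is acylated by F2. The chelated tetrahedral adduct should hold until work-up, so no proton exchange can occur. This gives methyl 5-[2,4-bis(benzyloxy)phenyl]-2-[6-methyl-2-oxo-6-(triethylsilyloxy)heptyl]-4-oxo-4H-pyran-3-carboxylate F3.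
  - KOtBu in THF (0 °C → rt) then closes ring A under equilibrating conditions, as in the Claisen cyclisation of 5-oxo esters to cyclohexane-1,3-diones. Only the carbon closure ends in an aromatic phenoxide, so it should collect the material as 3-[2,4-bis(benzyloxy)phenyl]-5,7-dihydroxy-6-[3-methyl-3-(triethylsilyloxy)butyl]-4H-chromen-4-one F4.
  - Bu4NF buffered with AcOH in THF removes the silyl group to give 14.

Step 4
- What may go wrong:
  - Condensation of the amide acetal at the acetyl methyl instead of the benzylic methylene would give the isomeric 2-benzyl pyranone.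
  - The acetal may O-methylate the acidic enol.
  - Liberated dimethylamine may cleave an acyl group from the triacylmethane.
- Fallback: the formyl carbon is placed on the arylacetic unit before the acetoacetate is attached, so no choice of site remains. It sets out from 3 and comes back at 8.
  - MeI and K2CO3 in DMF give methyl [2,4-bis(benzyloxy)phenyl]acetate F5.
  - Claisen formylation (HCO2Me, NaH, THF) gives methyl 2-[2,4-bis(benzyloxy)phenyl]-3-hydroxyprop-2-enoate F6.
  - O-Methylation (Me2SO4, K2CO3, DMF) gives methyl (E)-2-[2,4-bis(benzyloxy)phenyl]-3-methoxyprop-2-enoate F7; any Z isomer serves equally.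
  - LiOH in THF–H2O gives (E)-2-[2,4-bis(benzyloxy)phenyl]-3-methoxyprop-2-enoic acid F8.
  - (COCl)2 with cat. DMF gives (E)-2-[2,4-bis(benzyloxy)phenyl]-3-methoxyprop-2-enoyl chloride F9.
  - F9 C-acylates methyl acetoacetate 5 under MgCl2–pyridine to methyl 2-acetyl-4-[2,4-bis(benzyloxy)phenyl]-5-methoxy-3-oxopent-4-enoate F10. F10 is not isolated: on warming with AcOH its acetyl enol oxygen displaces methoxide by addition–elimination to give 8.

Step 3
- What may go wrong:
  - Pyridine may dehydrochlorinate the electron-rich arylacetyl chloride to a ketene that dimerises.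
  - Acylation may occur on oxygen.
  - The acetyl group may be lost by retro-Claisen cleavage during work-up.
- Fallback: the arylacetyl group is introduced through Meldrum's acid and the acetyl group is added last. It sets out from 4 and comes back at 6.
  - Acid chloride 4 with 2,2-dimethyl-1,3-dioxane-4,6-dione and pyridine in CH2Cl2 (0 °C) gives 5-{2-[2,4-bis(benzyloxy)phenyl]-1-hydroxyethylidene}-2,2-dimethyl-1,3-dioxane-4,6-dione F11.
  - Methanolysis in refluxing MeOH gives methyl 4-[2,4-bis(benzyloxy)phenyl]-3-oxobutanoate F12.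
  - C-Acetylation of F12 at C2 with AcCl, MgCl2 and pyridine in CH2Cl2 gives 6.

Further compounds
F1 | step 6 | 5-hydroxy-N-methoxy-N,5-dimethylhexanamide | CON(C)C(=O)CCCC(C)(C)O
F2 | step 6 | N-methoxy-N,5-dimethyl-5-(triethylsilyloxy)hexanamide | CON(C)C(=O)CCCC(C)(C)O[Si](CC)(CC)CC
F3 | step 6 | methyl 5-[2,4-bis(benzyloxy)phenyl]-2-[6-methyl-2-oxo-6-(triethylsilyloxy)heptyl]-4-oxo-4H-pyran-3-carboxylate | COC(=O)c1c(CC(=O)CCCC(C)(C)O[Si](CC)(CC)CC)occ(-c2ccc(OCc3ccccc3)cc2OCc2ccccc2)c1=O
F4 | step 6 | 3-[2,4-bis(benzyloxy)phenyl]-5,7-dihydroxy-6-[3-methyl-3-(triethylsilyloxy)butyl]-4H-chromen-4-one | CC[Si](CC)(CC)OC(C)(C)CCc1c(O)cc2occ(-c3ccc(OCc4ccccc4)cc3OCc3ccccc3)c(=O)c2c1O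
F5 | step 4 | methyl [2,4-bis(benzyloxy)phenyl]acetate | COC(=O)Cc1ccc(OCc2ccccc2)cc1OCc1ccccc1
F6 | step 4 | methyl 2-[2,4-bis(benzyloxy)phenyl]-3-hydroxyprop-2-enoate (enol of the formyl ester) | COC(=O)C(=CO)c1ccc(OCc2ccccc2)cc1OCc1ccccc1
F7 | step 4 | methyl (E)-2-[2,4-bis(benzyloxy)phenyl]-3-methoxyprop-2-enoate | CO/C=C(/C(=O)OC)c1ccc(OCc2ccccc2)cc1OCc1ccccc1
F8 | step 4 | (E)-2-[2,4-bis(benzyloxy)phenyl]-3-methoxyprop-2-enoic acid | CO/C=C(/C(=O)O)c1ccc(OCc2ccccc2)cc1OCc1ccccc1
F9 | step 4 | (E)-2-[2,4-bis(benzyloxy)phenyl]-3-methoxyprop-2-enoyl chloride | CO/C=C(/C(Cl)=O)c1ccc(OCc2ccccc2)cc1OCc1ccccc1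
F10 | step 4 | methyl 2-acetyl-4-[2,4-bis(benzyloxy)phenyl]-5-methoxy-3-oxopent-4-enoate | CO/C=C(/C(=O)C(C(C)=O)C(=O)OC)c1ccc(OCc2ccccc2)cc1OCc1ccccc1
F11 | step 3 | 5-{2-[2,4-bis(benzyloxy)phenyl]-1-hydroxyethylidene}-2,2-dimethyl-1,3-dioxane-4,6-dione | CC1(C)OC(=O)C(=C(O)Cc2ccc(OCc3ccccc3)cc2OCc2ccccc2)C(=O)O1
F12 | step 3 | methyl 4-[2,4-bis(benzyloxy)phenyl]-3-oxobutanoate | COC(=O)CC(=O)Cc1ccc(OCc2ccccc2)cc1OCc1ccccc1
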